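**Retrosynthetic overview** (eudesmane numbering C1–C15; ring A = C1–C5, C10; ring B = C5–C10)
1. Target ⇐ 3β-alcohol ⇐ 4-en-3-one ⇐ 3-methoxy-2,4-diene ester (propionylation, Luche reduction, enol ether hydrolysis).
2. Key disconnection: C1–C2 and C5–C10 together, by retro-[4+2] with CO2 put back, to an acyclic 6-alkyl-4-methoxy-5-methyl-2-pyrone carrying a 2-methylallyl group; rings A and B are formed together in one operation.
3. Enabling feature: in ring A the unit O–C3–C4(CH3)=C5 next to CH2-2 is the hydrolysed and reduced form of a 3-methoxy-2,4-diene, i.e. C3–C6 of a 4-methoxy-5-methyl-2-pyrone after CO2 loss; C10 with its methyl and C1 is a 2-methylallyl group held four carbons away (C6–C9 of ring B).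
4. Acyclic pyrone triene ⇐ acetylation and HNO2 elimination ⇐ asymmetric methallylboration (sets C8) ⇐ enamine Michael adduct (sets C7) of a pyronylpropanal with methyl 3-nitroacrylate.
5. Pyronylpropanal ⇐ allylation and oxidative cleavage of 4-methoxy-5,6-dimethyl-2-pyrone ⇐ O-methylation of 4-hydroxy-5,6-dimethyl-2-pyrone.

Key step: step 7

Assumption: 4-hydroxy-5,6-dimethyl-2H-pyran-2-one, methyl (E)-3-nitroacrylate and 2-methylallylboronic acid pinacol ester are taken as purchasable (the nitroacrylate is otherwise made from methyl acrylate by nitration and elimination).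

**Step 1**
Reactants: 1 4-hydroxy-5,6-dimethyl-2H-pyran-2-one
Product: 2 4-methoxy-5,6-dimethyl-2H-pyran-2-one
Conditions: Me2SO4, K2CO3, acetone, reflux
Reagents that add atoms: dimethyl sulfate, COS(=O)(=O)OC
Why: O-alkylation of the vinylogous acid (Williamson-type methylation) should take place at the 4-oxygen, as is usual for 4-hydroxy-2-pyrones, and no stereocentre is involved.

**Step 2**
Reactants: 2 4-methoxy-5,6-dimethyl-2H-pyran-2-one; 3 allyl bromide
Product: 4 6-(but-3-en-1-yl)-4-methoxy-5-methyl-2H-pyran-2-one
Conditions: LiN(iPr)2 (commercial solution), THF/DMPU, −78 °C; then 3, −78 → −20 °C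
Reagents that add atoms: none
Why: Kinetic deprotonation at the 6-methyl group, the only methyl group conjugated with the pyrone carbonyl, gives an extended lithium dienolate that is C-alkylated by allyl bromide (vinylogous enolate alkylation), and no stereocentre is formed.

**Step 3**
Reactants: 4 6-(but-3-en-1-yl)-4-methoxy-5-methyl-2H-pyran-2-one
Product: 6 3-(4-methoxy-5-methyl-2-oxo-2H-pyran-6-yl)propanal, via vicinal diol 5 (not isolated)
Conditions: OsO4 (2 mol %), NaIO4, 2,6-lutidine, 1,4-dioxane/H2O, rt
Reagents that add atoms: osmium tetroxide, O=[Os](=O)(=O)=O; sodium periodate, [Na+].[O-]I(=O)(=O)=O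
Why: In this Lemieux–Johnson oxidation OsO4 should dihydroxylate the monosubstituted terminal alkene in preference to the electron-poor, more highly substituted pyrone double bonds, and NaIO4 cleaves the diol to the aldehyde.

**Step 4**
Reactants: 6 3-(4-methoxy-5-methyl-2-oxo-2H-pyran-6-yl)propanal; 7 methyl (E)-3-nitroacrylate
Product: 8 methyl (2R,3R)-3-formyl-4-(4-methoxy-5-methyl-2-oxo-2H-pyran-6-yl)-2-(nitromethyl)butanoate
Conditions: (S)-2-[diphenyl(trimethylsilyloxy)methyl]pyrrolidine (10 mol %), ClCH2CO2H (20 mol %), CH2Cl2, 0 °C → rt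
Reagents that add atoms: none
Why: In this enamine-catalysed asymmetric Michael addition of an aldehyde to a nitroalkene the nitroacrylate is attacked at the ester-bearing carbon (β to NO2), which forms C7–C11, and the diaryl(silyloxy)methyl group blocks one face of the (E)-enamine so that C7 should be set as R in the syn adduct (C11 is erased in step 6).

**Step 5**
Reactants: 8 methyl (2R,3R)-3-formyl-4-(4-methoxy-5-methyl-2-oxo-2H-pyran-6-yl)-2-(nitromethyl)butanoate; 9 2-(2-methylallyl)-4,4,5,5-tetramethyl-1,3,2-dioxaborolane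
Product: 10 methyl (2R,3R,4R)-4-hydroxy-3-[(4-methoxy-5-methyl-2-oxo-2H-pyran-6-yl)methyl]-6-methyl-2-(nitromethyl)hept-6-enoate
Conditions: (R)-3,3′-bis(2,4,6-triisopropylphenyl)-1,1′-binaphthyl-2,2′-diyl hydrogen phosphate (5 mol %), PhMe, 4 Å MS, −30 °C; aq. NaHCO3 work-up
Reagents that add atoms: none
Why: In this chiral phosphoric acid-catalysed allylboration through a closed six-membered chair transition state the (R)-acid should direct the methallyl group to the aldehyde face that gives the 8R carbinol (the sense known for aldehydes whose substituent outranks the allyl CH2), while low temperature and neutral work-up should keep the γ-hydroxy ester from lactonising.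

**Step 6**
Reactants: 10 methyl (2R,3R,4R)-4-hydroxy-3-[(4-methoxy-5-methyl-2-oxo-2H-pyran-6-yl)methyl]-6-methyl-2-(nitromethyl)hept-6-enoate
Product: 12 methyl (3R,4R)-4-acetoxy-3-[(4-methoxy-5-methyl-2-oxo-2H-pyran-6-yl)methyl]-6-methyl-2-methylidenehept-6-enoate, via nitro acetate 11 (not isolated)
Conditions: Ac2O, pyridine, 4-(dimethylamino)pyridine (cat.), CH2Cl2, 0 °C; then 1,8-diazabicyclo[5.4.0]undec-7-ene (DBU), 0 °C → rt
Reagents that add atoms: acetic anhydride, CC(=O)OC(C)=O
Why: Acyl-transfer-catalysed O-acetylation at 0 °C should be faster than lactonisation, and DBU then removes the ester α-proton at C11 and expels nitrite (E1cB elimination of HNO2 from a β-nitro ester), which unveils the acrylate without touching C7 or C8.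

**Step 7**
Reactants: 12 methyl (3R,4R)-4-acetoxy-3-[(4-methoxy-5-methyl-2-oxo-2H-pyran-6-yl)methyl]-6-methyl-2-methylidenehept-6-enoate
Product: 14 methyl (7R,8R,10R)-8-acetoxy-3-methoxyeudesma-2,4,11(13)-trien-12-oate, via bridged lactone cycloadduct 13 (not isolated)
Conditions: 1,2-dichlorobenzene (0.01 M), 2,6-di-tert-butyl-4-methylphenol (cat.), Ar, 180 °C
Reagents that add atoms: none
Why: Heating brings the 1,1-disubstituted alkene C10=C1 over the pyrone diene (pyrone C3–C6 = C2–C5 of the target) in a thermal [4+2] cycloaddition that forms the C1–C2 and C5–C10 bonds and dearomatises the flat pyrone to the bridged lactone 13, which loses CO2 by retro-[4+2] at the same temperature to leave the 3-methoxy-2,4-diene of ring A; the closest known reaction type is the intramolecular Diels–Alder reaction of 2-pyrones carrying unactivated alkenyl tethers followed by CO2 extrusion. Ring B closes through C5–C10 as the tether ring of a fused cycloaddition (four-atom tether C6–C9) and ring A closes through C1–C2 as the new six-membered carbocycle, so the regiochemistry is fixed by the tether, and the acrylate, held only two atoms from the diene, cannot reach it. The only stereocentre that survives CO2 loss is the quaternary C10, and it is set by C7 and C8 through a chair-like tether that allylic strain with the C4 methyl group keeps on the ring-oxygen side of the pyrone. The step needs π-facial selectivity: in the chair leading to 14 the sp2-branched C7 substituent is equatorial and only the small acetoxy group is axial, where it meets the still nearly planar C10 methyl carbon and can turn its acetyl group outward, whereas the other chair would press the axial acrylate against the pyrone ring oxygen. This preference should be useful rather than complete, and the C10 epimer, being a diastereomer, should be separable. The step also needs chemoselectivity for the tethered alkene over intermolecular reactions of the acrylate, which high dilution and a radical inhibitor should secure.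

**Step 8**
Reactants: 14 methyl (7R,8R,10R)-8-acetoxy-3-methoxyeudesma-2,4,11(13)-trien-12-oate
Product: 15 methyl (7R,8R,10R)-8-acetoxy-3-oxoeudesma-4,11(13)-dien-12-oate
Conditions: 0.5 M aq. HCl, THF, 0 °C → rt
Reagents that add atoms: water, O
Why: In this hydrolysis of a 2-alkoxy-1,3-diene (enol ether hydrolysis) protonation at C2 gives the oxocarbenium ion conjugated with C4=C5, water adds at C3 and methanol leaves, so the conjugated 4-en-3-one should form directly while the acetate, the methyl ester and the acrylate survive dilute acid.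

**Step 9**
Reactants: 15 methyl (7R,8R,10R)-8-acetoxy-3-oxoeudesma-4,11(13)-dien-12-oate
Product: 16 methyl (3S,7R,8R,10R)-8-acetoxy-3-hydroxyeudesma-4,11(13)-dien-12-oate
Conditions: NaBH4, CeCl3·7H2O, MeOH, −78 °C
Reagents that add atoms: none
Why: In this Luche reduction (1,2-selective hydride addition to an enone) hydride should add axially from the α-face of the ring A half-chair, as in 4-en-3-ones that carry a 10β-methyl group, to give the pseudo-equatorial 3β-alcohol (3S), and at −78 °C the acrylate and both esters should not be reduced.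

**Step 10**
Reactants: 16 methyl (3S,7R,8R,10R)-8-acetoxy-3-hydroxyeudesma-4,11(13)-dien-12-oate
Product: 17 methyl (3S,7R,8R,10R)-8-acetoxy-3-(propanoyloxy)eudesma-4,11(13)-dien-12-oate (CNP0198123.1; 3β-propanoyloxy, 8β-acetoxy, 7α-H, 10β-methyl)
Conditions: (EtCO)2O, Et3N, 4-(dimethylamino)pyridine (cat.), CH2Cl2, 0 °C → rt
Reagents that add atoms: propionic anhydride, CCC(=O)OC(=O)CC
Why: Acyl-transfer-catalysed esterification of the secondary allylic alcohol proceeds with retention at C3 and should complete the target.

**Compound list**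
1 | 4-hydroxy-5,6-dimethyl-2H-pyran-2-one | CC1=C(C)C(O)=CC(=O)O1 | starting material
2 | 4-methoxy-5,6-dimethyl-2H-pyran-2-one | CC1=C(C)C(OC)=CC(=O)O1 | intermediate
3 | allyl bromide | C=CCBr | starting material
4 | 6-(but-3-en-1-yl)-4-methoxy-5-methyl-2H-pyran-2-one | C=CCCC1=C(C)C(OC)=CC(=O)O1 | intermediate
5 | 6-(3,4-dihydroxybutyl)-4-methoxy-5-methyl-2H-pyran-2-one (racemic at the carbinol carbon, which is lost on cleavage) | OCC(O)CCC1=C(C)C(OC)=CC(=O)O1 | intermediate
6 | 3-(4-methoxy-5-methyl-2-oxo-2H-pyran-6-yl)propanal | O=CCCC1=C(C)C(OC)=CC(=O)O1 | intermediate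
7 | methyl (E)-3-nitroacrylate | COC(=O)/C=C/[N+](=O)[O-] | starting material
8 | methyl (2R,3R)-3-formyl-4-(4-methoxy-5-methyl-2-oxo-2H-pyran-6-yl)-2-(nitromethyl)butanoate | O=C[C@H](CC1=C(C)C(OC)=CC(=O)O1)[C@H](C[N+](=O)[O-])C(=O)OC | intermediate
9 | 2-(2-methylallyl)-4,4,5,5-tetramethyl-1,3,2-dioxaborolane | C=C(C)CB1OC(C)(C)C(C)(C)O1 | starting material
10 | methyl (2R,3R,4R)-4-hydroxy-3-[(4-methoxy-5-methyl-2-oxo-2H-pyran-6-yl)methyl]-6-methyl-2-(nitromethyl)hept-6-enoate | C=C(C)C[C@@H](O)[C@H](CC1=C(C)C(OC)=CC(=O)O1)[C@H](C[N+](=O)[O-])C(=O)OC | intermediate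
11 | methyl (2R,3R,4R)-4-acetoxy-3-[(4-methoxy-5-methyl-2-oxo-2H-pyran-6-yl)methyl]-6-methyl-2-(nitromethyl)hept-6-enoate | C=C(C)C[C@@H](OC(C)=O)[C@H](CC1=C(C)C(OC)=CC(=O)O1)[C@H](C[N+](=O)[O-])C(=O)OC | intermediate
12 | methyl (3R,4R)-4-acetoxy-3-[(4-methoxy-5-methyl-2-oxo-2H-pyran-6-yl)methyl]-6-methyl-2-methylidenehept-6-enoate | C=C(C)C[C@@H](OC(C)=O)[C@H](CC1=C(C)C(OC)=CC(=O)O1)C(=C)C(=O)OC | intermediate
13 | bridged lactone cycloadduct of 12 (2-oxabicyclo[2.2.2]oct-5-en-3-one spanning C2 and C5 of ring A, lactone oxygen on C5; 3-methoxy, 8-acetoxy; 7R,8R,10R) | C=C(C(=O)OC)[C@H]1C[C@@]23OC(=O)[C@@H](C(OC)=C2C)C[C@]3(C)C[C@H]1OC(C)=O | intermediate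
14 | methyl (7R,8R,10R)-8-acetoxy-3-methoxyeudesma-2,4,11(13)-trien-12-oate | C=C(C(=O)OC)[C@H]1CC2=C(C)C(OC)=CC[C@]2(C)C[C@H]1OC(C)=O | intermediate
15 | methyl (7R,8R,10R)-8-acetoxy-3-oxoeudesma-4,11(13)-dien-12-oate | C=C(C(=O)OC)[C@H]1CC2=C(C)C(=O)CC[C@]2(C)C[C@H]1OC(C)=O | intermediate
16 | methyl (3S,7R,8R,10R)-8-acetoxy-3-hydroxyeudesma-4,11(13)-dien-12-oate | C=C(C(=O)OC)[C@H]1CC2=C(C)[C@@H](O)CC[C@]2(C)C[C@H]1OC(C)=O | intermediate
17 | methyl (3S,7R,8R,10R)-8-acetoxy-3-(propanoyloxy)eudesma-4,11(13)-dien-12-oate (CNP0198123.1) | C=C(C(=O)OC)[C@H]1CC2=C(C)[C@@H](OC(=O)CC)CC[C@]2(C)C[C@H]1OC(C)=O | target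

**Step count**
Total steps: 10. Longest linear sequence: 10 steps (1 → 17).

**Steps most likely to fail, with fallbacks**

Step 7 (key step). Facial discrimination in the chair-like tether may be incomplete, because the chair with the C7 group axial delivers the C10 epimer; at 180 °C the acrylate may also be consumed by ene or intermolecular cycloaddition processes. The fallback sets out from 10 and returns at 14, and runs the cycloaddition before the acrylate is unveiled. Compound 10 is only acetylated (Ac2O, pyridine, 4-(dimethylamino)pyridine, 0 °C, no DBU) and the nitro acetate 11 is isolated. Thermolysis of 11 under the conditions of step 7, with propylene oxide as acid scavenger, should pass through the bridged lactone cycloadduct of the nitro ester series F1 and give methyl (7R,8R,10R,11R)-8-acetoxy-3-methoxy-13-nitroeudesma-2,4-dien-12-oate F2. Here the sp3-branched CH(CO2Me)CH2NO2 group is a stronger equatorial anchor at C7 and no second electron-poor alkene is present. DBU (CH2Cl2, 0 °C) then eliminates HNO2 (E1cB) and gives 14.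

Step 5. Mismatched double stereodifferentiation with the existing centres may lower the selectivity at C8, the acid catalyst may enolise the α-branched aldehyde (epimerisation at C7), or the γ-hydroxy ester may lactonise. The fallback sets out from 8 and returns at 10, and sets C8 by ketone reduction instead of by carbon–carbon bond formation. An indium-mediated Barbier methallylation (In, 3-bromo-2-methylpropene, THF/H2O) gives 10 together with its C8 epimer methyl (2R,3R,4S)-4-hydroxy-3-[(4-methoxy-5-methyl-2-oxo-2H-pyran-6-yl)methyl]-6-methyl-2-(nitromethyl)hept-6-enoate F3. Dess–Martin oxidation of the mixture gives methyl (2R,3R)-3-[(4-methoxy-5-methyl-2-oxo-2H-pyran-6-yl)methyl]-6-methyl-2-(nitromethyl)-4-oxohept-6-enoate F4, which is used without delay. Corey–Bakshi–Shibata reduction with the (S)-methyl oxazaborolidine and catecholborane (PhMe, −78 °C) should then deliver 10 under catalyst control.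

Step 9. Hydride may be delivered to the β-face of the enone (3α-alcohol), or the acrylate may undergo conjugate reduction. The fallback sets out from 15 and returns at 17; it uses the face the substrate prefers and inverts on esterification. Catalyst-controlled 1,2-reduction (Corey–Bakshi–Shibata reduction with the (S)-methyl oxazaborolidine and catecholborane, −78 °C) gives methyl (3R,7R,8R,10R)-8-acetoxy-3-hydroxyeudesma-4,11(13)-dien-12-oate F5, the 3α-alcohol. Mitsunobu esterification with propanoic acid (PPh3, diisopropyl azodicarboxylate, THF, 0 °C) then installs the propionate with inversion at C3 and gives 17 directly.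

**Further compounds**
F1 | step 7 | bridged lactone cycloadduct of 11 (nitro ester series; 2-oxabicyclo[2.2.2]oct-5-en-3-one spanning C2 and C5; 7R,8R,10R,11R) | COC(=O)[C@@H](C[N+](=O)[O-])[C@H]1C[C@@]23OC(=O)[C@@H](C(OC)=C2C)C[C@]3(C)C[C@H]1OC(C)=O
F2 | step 7 | methyl (7R,8R,10R,11R)-8-acetoxy-3-methoxy-13-nitroeudesma-2,4-dien-12-oate | COC(=O)[C@@H](C[N+](=O)[O-])[C@H]1CC2=C(C)C(OC)=CC[C@]2(C)C[C@H]1OC(C)=O
F3 | step 5 | methyl (2R,3R,4S)-4-hydroxy-3-[(4-methoxy-5-methyl-2-oxo-2H-pyran-6-yl)methyl]-6-methyl-2-(nitromethyl)hept-6-enoate | C=C(C)C[C@H](O)[C@H](CC1=C(C)C(OC)=CC(=O)O1)[C@H](C[N+](=O)[O-])C(=O)OC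
F4 | step 5 | methyl (2R,3R)-3-[(4-methoxy-5-methyl-2-oxo-2H-pyran-6-yl)methyl]-6-methyl-2-(nitromethyl)-4-oxohept-6-enoate | C=C(C)CC(=O)[C@H](CC1=C(C)C(OC)=CC(=O)O1)[C@H](C[N+](=O)[O-])C(=O)OC
F5 | step 9 | methyl (3R,7R,8R,10R)-8-acetoxy-3-hydroxyeudesma-4,11(13)-dien-12-oate | C=C(C(=O)OC)[C@H]1CC2=C(C)[C@H](O)CC[C@]2(C)C[C@H]1OC(C)=O
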